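**Retrosynthetic overview**
1. Target 17 comes from twofold NBS bromination (para, then ortho to OH) of debromolaurinterol 15; the cyclopropane of 15 is made last, by phenol-directed Simmons–Smith reaction of cyclopentenyl phenol 14.
2. The cyclopentene (13, then 14) comes from intramolecular McMurry coupling of 1,5-keto aldehyde 12.
3. 12 comes from δ-lactone 10 (MeLi, then oxidation); 10 comes from hydroxypropyl benzofuranone 8 by translactonisation and O-methylation.
4. Key C–C bond (quaternary C–CH2): enantioselective intermolecular Michael addition of benzofuranone 5 to acrolein 6, giving 7.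
5. 5 comes from acetophenone 1 (O-methylation, TosMIC reductive cyanation, HBr hydrolysis/lactonisation). Ring order: lactone of 5 (temporary), oxanone of 10 (temporary), cyclopentene, cyclopropane.

The catalyst pseudoenantiomer that leads to the (S) adduct 7 is assigned by a test reaction.

**Step 1**
Reactants: 1 1-(2-hydroxy-4-methylphenyl)ethan-1-one
Product: 2 1-(2-methoxy-4-methylphenyl)ethan-1-one
Conditions: MeI, K2CO3, DMF, 40 °C
Reagents that add atoms: iodomethane, CI
Why: Williamson ether synthesis on the phenoxide caps the phenol so that the ketone is not deactivated as an o-phenoxide in the next step; no stereocentre is involved.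

**Step 2**
Reactants: 2 1-(2-methoxy-4-methylphenyl)ethan-1-one
Product: 3 rac-2-(2-methoxy-4-methylphenyl)propanenitrile
Conditions: TosMIC, t-BuOK, DME/EtOH, 0 → 35 °C
Reagents that add atoms: p-toluenesulfonylmethyl isocyanide (TosMIC), Cc1ccc(cc1)S(=O)(=O)C[N+]#[C-]
Why: Van Leusen reductive cyanation (TosMIC carbanion addition, oxazoline formation, loss of sulfinate and formate) turns the aryl methyl ketone directly into the homologous secondary nitrile; the new stereocentre is racemic and is erased by enolisation in step 4.

**Step 3**
Reactants: 3 rac-2-(2-methoxy-4-methylphenyl)propanenitrile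
Product: 5 rac-3,6-dimethyl-1-benzofuran-2(3H)-one, via hydroxy acid 4 (not isolated)
Conditions: 48% aq HBr, AcOH, reflux; then toluene azeotrope
Reagents that add atoms: water, O
Why: In hot HBr/AcOH the nitrile is hydrolysed to the acid, the aryl methyl ether is cleaved by SN2 attack of bromide, and the resulting o-hydroxyaryl acid closes spontaneously to the five-membered aryl lactone (acid-mediated lactonisation).

**Step 4**
Reactants: 5 rac-3,6-dimethyl-1-benzofuran-2(3H)-one; 6 prop-2-enal (acrolein)
Product: 7 3-[(3S)-3,6-dimethyl-2-oxo-2,3-dihydro-1-benzofuran-3-yl]propanal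
Conditions: acrolein (2 equiv), 9-O-benzylcupreine or 9-O-benzylcupreidine (10 mol%, whichever delivers (S)-7), CH2Cl2, −30 °C, under Ar
Reagents that add atoms: none
Why: Organocatalytic enantioselective Michael addition, in which the quinuclidine nitrogen deprotonates the acidic lactone C3–H (pKa about 14), the 6'-OH of the catalyst hydrogen-bonds acrolein, and C–C bond formation on one face of the ion-paired planar enolate sets the quaternary (3S) centre from which all other stereocentres of the target are later derived.

**Step 5**
Reactants: 7 3-[(3S)-3,6-dimethyl-2-oxo-2,3-dihydro-1-benzofuran-3-yl]propanal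
Product: 8 (3S)-3-(3-hydroxypropyl)-3,6-dimethyl-1-benzofuran-2(3H)-one
Conditions: NaBH4 (0.5 equiv), THF/EtOH, −30 °C; then aq NH4Cl
Reagents that add atoms: none
Why: Chemoselective borohydride reduction, in which the aldehyde is reduced within minutes at low temperature while the hindered aryl lactone is left, also removes the risk of retro-Michael cleavage and does not touch the quaternary centre.

**Step 6**
Reactants: 8 (3S)-3-(3-hydroxypropyl)-3,6-dimethyl-1-benzofuran-2(3H)-one
Product: 10 (3S)-3-(2-methoxy-4-methylphenyl)-3-methyloxan-2-one, via phenolic δ-lactone 9 (not isolated)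
Conditions: K2CO3, MeI, DMF, 40 °C
Reagents that add atoms: iodomethane, CI
Why: Base-mediated translactonisation (intramolecular acyl transfer from the aryl ester to the primary alcohol through a six-membered ring) is pulled to the δ-lactone side by formation of the phenoxide, which is trapped irreversibly by Williamson O-methylation; no bond to the stereocentre is broken.

**Step 7**
Reactants: 10 (3S)-3-(2-methoxy-4-methylphenyl)-3-methyloxan-2-one
Product: 11 (3S)-6-hydroxy-3-(2-methoxy-4-methylphenyl)-3-methylhexan-2-one
Conditions: MeLi (1.15 equiv), THF, −78 °C; then H2O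
Reagents that add atoms: methyllithium, [Li]C
Why: Mono-addition of an organolithium to a lactone, in which the lithium hemiketal alkoxide is stable at −78 °C and the quaternary α-carbon (no α-H, strong shielding) blocks enolisation and a second addition, so that the quench releases the methyl ketone (in equilibrium with its six-membered cyclic hemiketal).

**Step 8**
Reactants: 11 (3S)-6-hydroxy-3-(2-methoxy-4-methylphenyl)-3-methylhexan-2-one
Product: 12 (4S)-4-(2-methoxy-4-methylphenyl)-4-methyl-5-oxohexanal
Conditions: Dess–Martin periodinane, CH2Cl2, rt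
Reagents that add atoms: none
Why: Dess–Martin oxidation of the primary alcohol under near-neutral conditions gives the aldehyde without aldol cyclisation, the hemiketal form draining through the open hydroxy ketone.

**Step 9**
Reactants: 12 (4S)-4-(2-methoxy-4-methylphenyl)-4-methyl-5-oxohexanal
Product: 13 1-[(1R)-1,2-dimethylcyclopent-2-en-1-yl]-2-methoxy-4-methylbenzene
Conditions: TiCl3(DME)1.5, Zn–Cu couple, DME, reflux, 12 added over 30 h
Reagents that add atoms: none
Why: Intramolecular McMurry reductive carbonyl coupling by low-valent titanium joins the ketone and aldehyde carbons into the trisubstituted alkene of a five-membered ring, a favoured closure that tolerates the flanking quaternary carbon; the stereocentre is unchanged in space and its descriptor switches from S to R only because the priorities change.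

**Step 10**
Reactants: 13 1-[(1R)-1,2-dimethylcyclopent-2-en-1-yl]-2-methoxy-4-methylbenzene
Product: 14 2-[(1R)-1,2-dimethylcyclopent-2-en-1-yl]-5-methylphenol
Conditions: NaSEt (4 equiv), DMF, 140 °C; then cold 1 M HCl to pH 6
Reagents that add atoms: none
Why: SN2 demethylation of the aryl methyl ether by ethanethiolate runs under basic, non-acidic conditions, so the liberated phenol cannot add to the neighbouring alkene.

**Step 11**
Reactants: 14 2-[(1R)-1,2-dimethylcyclopent-2-en-1-yl]-5-methylphenol
Product: 15 2-[(1S,2R,5R)-1,2-dimethylbicyclo[3.1.0]hexan-2-yl]-5-methylphenol (debromolaurinterol)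
Conditions: Et2Zn (2.2 equiv), CH2I2 (4.4 equiv), CH2Cl2, 0 °C → rt; then aq NH4Cl
Reagents that add atoms: diiodomethane, ICI
Why: Hydroxyl-directed Simmons–Smith (Furukawa) cyclopropanation, in which the zinc phenoxide carries the iodomethylzinc carbenoid and delivers CH2 to the alkene face on which the aryl group sits, forms the cyclopropane cis to the aryl group and so sets C1 (S) and C5 (R) from the existing C2 (R) centre.

**Step 12**
Reactants: 15 2-[(1S,2R,5R)-1,2-dimethylbicyclo[3.1.0]hexan-2-yl]-5-methylphenol
Product: 17 2,4-dibromo-6-[(1S,2R,5R)-1,2-dimethylbicyclo[3.1.0]hexan-2-yl]-3-methylphenol, via laurinterol 16 (not isolated)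
Conditions: NBS (2.1 equiv), NaHCO3, MeCN, 0 °C → rt, dark
Reagents that add atoms: N-bromosuccinimide, O=C1CCC(=O)N1Br
Why: Electrophilic aromatic substitution by NBS occurs first para and then ortho to the hydroxyl group (the other ortho position carries the bicycle and the remaining C–H is meta to OH), and since NBS gives succinimide and not HBr the acid-labile cyclopropane and all stereocentres survive.

**Compound list**
1 | 1-(2-hydroxy-4-methylphenyl)ethan-1-one | CC(=O)c1ccc(C)cc1O | starting material
2 | 1-(2-methoxy-4-methylphenyl)ethan-1-one | COc1cc(C)ccc1C(C)=O | intermediate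
3 | rac-2-(2-methoxy-4-methylphenyl)propanenitrile | COc1cc(C)ccc1C(C)C#N | intermediate
4 | rac-2-(2-hydroxy-4-methylphenyl)propanoic acid (not isolated) | Cc1ccc(C(C)C(=O)O)c(O)c1 | intermediate
5 | rac-3,6-dimethyl-1-benzofuran-2(3H)-one | Cc1ccc2c(c1)OC(=O)C2C | intermediate
6 | prop-2-enal (acrolein) | C=CC=O | starting material
7 | 3-[(3S)-3,6-dimethyl-2-oxo-2,3-dihydro-1-benzofuran-3-yl]propanal | Cc1ccc2c(c1)OC(=O)[C@@]2(C)CCC=O | intermediate
8 | (3S)-3-(3-hydroxypropyl)-3,6-dimethyl-1-benzofuran-2(3H)-one | Cc1ccc2c(c1)OC(=O)[C@@]2(C)CCCO | intermediate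
9 | (3S)-3-(2-hydroxy-4-methylphenyl)-3-methyloxan-2-one (not isolated) | Cc1ccc(c(O)c1)[C@]1(C)CCCOC1=O | intermediate
10 | (3S)-3-(2-methoxy-4-methylphenyl)-3-methyloxan-2-one | COc1cc(C)ccc1[C@]1(C)CCCOC1=O | intermediate
11 | (3S)-6-hydroxy-3-(2-methoxy-4-methylphenyl)-3-methylhexan-2-one | COc1cc(C)ccc1[C@](C)(CCCO)C(C)=O | intermediate
12 | (4S)-4-(2-methoxy-4-methylphenyl)-4-methyl-5-oxohexanal | COc1cc(C)ccc1[C@](C)(CCC=O)C(C)=O | intermediate
13 | 1-[(1R)-1,2-dimethylcyclopent-2-en-1-yl]-2-methoxy-4-methylbenzene | COc1cc(C)ccc1[C@]1(C)CCC=C1C | intermediate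
14 | 2-[(1R)-1,2-dimethylcyclopent-2-en-1-yl]-5-methylphenol | Cc1ccc(c(O)c1)[C@]1(C)CCC=C1C | intermediate
15 | 2-[(1S,2R,5R)-1,2-dimethylbicyclo[3.1.0]hexan-2-yl]-5-methylphenol (debromolaurinterol) | Cc1ccc(c(O)c1)[C@]1(C)CC[C@@H]2C[C@@]21C | intermediate
16 | 4-bromo-2-[(1S,2R,5R)-1,2-dimethylbicyclo[3.1.0]hexan-2-yl]-5-methylphenol (laurinterol, not isolated) | Cc1cc(O)c(cc1Br)[C@]1(C)CC[C@@H]2C[C@@]21C | intermediate
17 | 2,4-dibromo-6-[(1S,2R,5R)-1,2-dimethylbicyclo[3.1.0]hexan-2-yl]-3-methylphenol | Cc1c(Br)cc([C@]2(C)CC[C@@H]3C[C@@]32C)c(O)c1Br | target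

**Total step count:** 12. **Longest linear sequence:** 12 steps (1 → 17); acrolein 6 enters in step 4.

**Steps most likely to fail**

Step 4 (enantioselective Michael addition). The level of induction with a 3-methyl benzofuranone and acrolein is not secured, and acrolein can polymerise under amine catalysis. A modest ee can be raised by recrystallising lactone 10. The fallback sets out from 5 and comes back at 8. It changes the acceptor to a two-point-binding acrylamide and the control element to a thiourea. Compound 5 adds to 1-(3,5-dimethyl-1H-pyrazol-1-yl)prop-2-en-1-one under N-[3,5-bis(trifluoromethyl)phenyl]-N′-[(8α,9S)-6′-methoxycinchonan-9-yl]thiourea (10 mol%, toluene, −20 °C; the quinidine-derived analogue if the other sense is needed). This gives (3S)-3-[3-(3,5-dimethyl-1H-pyrazol-1-yl)-3-oxopropyl]-3,6-dimethyl-1-benzofuran-2(3H)-one F1. NaBH4 (THF/H2O, 0 °C) then reduces the activated acyl pyrazole straight to the primary alcohol 8, releasing 3,5-dimethylpyrazole.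

Step 7 (single MeLi addition to the lactone). Double addition to the tertiary alcohol or incomplete conversion of the hindered lactone are the risks. The fallback sets out from 10 and comes back at 11. Me(MeO)NH·HCl with i-PrMgCl (THF, −20 → 0 °C) opens the lactone to (2S)-5-hydroxy-N-methoxy-2-(2-methoxy-4-methylphenyl)-N,2-dimethylpentanamide F2. F2 is kept in the flask as its magnesium alkoxide so that it cannot relactonise. MeLi added to the same flask gives a chelated tetrahedral intermediate that cannot add a second time and releases ketone 11 only on quench.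

Step 9 (McMurry coupling). The low-valent titanium reagent is capricious, and pinacol, reduction or aldol (cyclohexenone) by-products can take over. The fallback sets out from 12 and comes back at 13. It replaces reductive coupling by olefination and metathesis. Ph3P=CH2 (4 equiv, from Ph3PCH3Br and KHMDS, THF, −78 °C → reflux) methylenates the aldehyde first and then the ketone, giving 1-[(3R)-2,3-dimethylhepta-1,6-dien-3-yl]-2-methoxy-4-methylbenzene F3. Ring-closing metathesis with second-generation Grubbs catalyst, RuCl2(=CHPh)(H2IMes)(PCy3) (5 mol%, CH2Cl2, 40 °C), closes F3 to 13.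

**Further compounds**
F1 | step 4 | (3S)-3-[3-(3,5-dimethyl-1H-pyrazol-1-yl)-3-oxopropyl]-3,6-dimethyl-1-benzofuran-2(3H)-one | Cc1ccc2c(c1)OC(=O)[C@@]2(C)CCC(=O)n1nc(C)cc1C
F2 | step 7 | (2S)-5-hydroxy-N-methoxy-2-(2-methoxy-4-methylphenyl)-N,2-dimethylpentanamide | COc1cc(C)ccc1[C@](C)(CCCO)C(=O)N(C)OC
F3 | step 9 | 1-[(3R)-2,3-dimethylhepta-1,6-dien-3-yl]-2-methoxy-4-methylbenzene | COc1cc(C)ccc1[C@](C)(CCC=C)C(C)=C
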